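**Direct plan and its weak points**

A direct plan would dress bought 2-methoxy-6-methylbenzoic acid A1 as the ring B phenol A2 (tert-butyl ester formation, lateral lithiation and butylation, C–H borylation with [Ir(OMe)(cod)]2/B2pin2, oxidation). It would acylate A2 with dec-2-ynoic acid A3 to the aryl ynoate A4, build ring A on A4 by a Diels–Alder reaction with the silyl ketene acetal diene A5 and aromatisation to the tert-butyl ester A6, and end with acidolysis. Its weakest steps would be:
- The three-step dressing of the arene: an esterification, a carbanion alkylation and a C–H oxidation would add no more than a butyl group and a hydroxyl.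
- The carbodiimide/DMAP coupling of the alk-2-ynoic acid: DMAP addition to the ynoate, allenoate formation and N-acylurea formation would compete.
- The late thermal cycloaddition, the step least welcome on precious material: ring closure and regiochemistry would rest on polarisation alone, the β-heptyl group would slow the dienophile, and the nucleophilic diene could cleave the activated aryl ester.

**Plan of the new route**

- The depside C(=O)–O bond is cut last. Each ring is then cut between C1 and its alkyl-bearing neighbour (C1–C2 in ring A, C1–C6 in ring B), so both unfold to tetraketide chains: octanoyl or hexanoyl starter plus three acetate units.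
- The enabling feature is that ring A is a salicylate: O6 is ortho to the C1 carboxyl carbon, so this pair can be carried from the first step as the 1,3-dioxin-4-one of the diketene–acetone adduct, on which the chain is grown.
- Aldol aromatisation (key step) gives ring A as a benzodioxinone. O4 is then the only free phenol, and C1 is an acyl donor that sets O6–H free in the act of acylating ring B.
- Ring B comes from a 4-methoxypyran-2-one whose enol ether is already the C2 methoxy group; base isomerises it to the 4-hydroxy acid.
- Ring A arises first (step 3), ring B second (step 6), the ester bond last (step 7). No ring is built on an ester, no ynoate or ketene acetal is used, no arene is dressed, and nothing is deprotected.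

Key step: step 3

Remark: in each ring C1 bears the carboxyl carbon. Ring A is the acyl ring (heptyl C2, methoxy C4, hydroxyl C6) and ring B the phenol ring (methoxy C2, acyloxy C4, pentyl C6). N-methoxy-N-methyloctanamide is taken as a catalogue compound.

**Route**

Step 1
Reactants: 1 2,2,6-trimethyl-4H-1,3-dioxin-4-one; 2 acetyl chloride
Product: 4 2,2-dimethyl-6-(2-oxopropyl)-4H-1,3-dioxin-4-one, via lithium dienolate 3 (not isolated)
Conditions: 1 (2.0 equiv), LiN(SiMe3)2 (2.0 equiv), THF, −78 °C; 2 (1.0 equiv), −78 °C; aq. NH4Cl
Reagents that add atoms: none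
Why: Kinetic γ-deprotonation of the vinylogous ester should give the dienolate, which the acid chloride acylates at the exocyclic carbon (crossed Claisen condensation), the second equivalent of dienolate taking up the proton of the more acidic product.

Step 2
Reactants: 4 2,2-dimethyl-6-(2-oxopropyl)-4H-1,3-dioxin-4-one; 5 N-methoxy-N-methyloctanamide
Product: 7 6-(2,4-dioxoundecyl)-2,2-dimethyl-4H-1,3-dioxin-4-one, via dilithium dianion 6 (not isolated)
Conditions: LiN(iPr)2 (2.2 equiv), THF, −78 → −40 °C; 5 (1.0 equiv), −78 → −10 °C; cold 1 M HCl to pH 3; crude 7 taken on without chromatography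
Reagents that add atoms: none
Why: In the β-dicarbonyl-type dianion the carbanion formed last, at the methyl terminus, is the more nucleophilic site and should be acylated there by the Weinreb amide, whose chelated tetrahedral adduct prevents a second addition (Claisen condensation of a keto-dioxinone dianion).

Step 3
Reactants: 7 6-(2,4-dioxoundecyl)-2,2-dimethyl-4H-1,3-dioxin-4-one
Product: 9 5-heptyl-7-hydroxy-2,2-dimethyl-4H-1,3-benzodioxin-4-one, via cyclic aldol adduct 8 (not isolated)
Conditions: Et3N (3 equiv), CH2Cl2, 0 °C → rt; 1 M HCl wash
Reagents that add atoms: none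
Why: Triethylamine should deprotonate C1′ of the side chain (between the dioxinone and the C2′ ketone), and the delocalised dienolate should add from dioxinone C5 to the heptyl-bearing ketone carbon C4′ (intramolecular vinylogous aldol addition); E1cB loss of water from 8 and enolisation of the remaining ketone then give the phenol, which copies the C2–C7 folding of a tetraketide. The closest known reaction type is the amine- or carbonate-mediated aromatisation of diketo-dioxinones to 7-hydroxy-2,2-dimethyl-1,3-benzodioxin-4-ones. Ring A closes as a six-membered carbocycle by 6-(enolendo)-exo-trig C–C bond formation between the carbons that become C1 and C2 of ring A. The two stereocentres of 8 form without control and both are erased on aromatisation, so none has to be set. The step needs aldol closure and not Claisen closure or lactonisation, and the substrate secures it: the carboxyl carbon is locked in the dioxinone as a vinylogous carbonate that is no acyl acceptor, and C5 onto C4′ is the only six-membered C–C closure open to the chain. The chain sequence alone places heptyl at C2, the free hydroxyl at C4 and the acetonide-bound oxygen at C6.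

Step 4
Reactants: 9 5-heptyl-7-hydroxy-2,2-dimethyl-4H-1,3-benzodioxin-4-one
Product: 10 5-heptyl-7-methoxy-2,2-dimethyl-4H-1,3-benzodioxin-4-one
Conditions: MeI (1.5 equiv), K2CO3 (1.5 equiv), acetone, 40 °C
Reagents that add atoms: iodomethane, CI
Why: Williamson O-methylation of the only free phenol should be clean, since the other ring oxygen is held in the acetonide, so the C4-methoxy/C6-hydroxy pattern of ring A needs no selectivity.

Step 5
Reactants: 11 4-methoxy-6-methyl-2H-pyran-2-one; 12 hexanoyl chloride
Product: 14 4-methoxy-6-(2-oxoheptyl)-2H-pyran-2-one, via lithiated pyranone 13 (not isolated)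
Conditions: 11 (2.0 equiv), LiN(SiMe3)2 (2.0 equiv), THF, −78 °C; 12 (1.0 equiv), −78 → −40 °C; aq. NH4Cl
Reagents that add atoms: none
Why: Lateral (vinylogous) deprotonation of the 6-methyl group should give the pyranone dienolate, which the acid chloride acylates at the exocyclic carbon (crossed Claisen condensation), the second equivalent of anion buffering the more acidic product.

Step 6
Reactants: 14 4-methoxy-6-(2-oxoheptyl)-2H-pyran-2-one
Product: 16 4-hydroxy-2-methoxy-6-pentylbenzoic acid, via open-chain dioxo enoate 15 (not isolated)
Conditions: 2 M aq. KOH (5 equiv), 1,4-dioxane, Ar, rt → 45 °C; 2 M HCl to pH 2 at 0 °C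
Reagents that add atoms: potassium hydroxide, [K+].[OH-]
Why: This relies on the base-induced ring transformation of 6-(2-oxoalkyl)pyran-2-ones into resorcylates: hydroxide should open the lactone at C2 to the (E)-enoate 15, whose ketone dienolate adds from C2 to the C7 ketone (intramolecular aldol condensation), and loss of water gives the arene with the enol ether as the C2 methoxy group, the C5 carbonyl as the free C4 phenol and the acid unesterified because no alcohol is present.

Step 7
Reactants: 16 4-hydroxy-2-methoxy-6-pentylbenzoic acid; 10 5-heptyl-7-methoxy-2,2-dimethyl-4H-1,3-benzodioxin-4-one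
Product: 17 4-[(2-heptyl-6-hydroxy-4-methoxybenzoyl)oxy]-2-methoxy-6-pentylbenzoic acid (target)
Conditions: NaH (2.1 equiv), DMF, 0 °C → rt; 10 (1.1 equiv), 60–80 °C; 1 M HCl, 0 °C
Reagents that add atoms: none
Why: In this nucleophilic acyl substitution the C4 aryloxide of the dianion of 16, a full-strength phenoxide because a para carboxylate barely withdraws, should add to the lactone carbonyl of 10 and collapse with loss of acetone to the salicylate ester and the chelated O6 phenoxide irreversibly, while the carboxylate flanked by methoxy and pentyl is too hindered to compete (alkoxide opening of 2,2-dimethyl-1,3-benzodioxin-4-ones to salicylate esters).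

**Compound list**

1 | 2,2,6-trimethyl-4H-1,3-dioxin-4-one | CC1=CC(=O)OC(C)(C)O1 | starting material
2 | acetyl chloride | CC(Cl)=O | starting material
3 | lithium 2,2-dimethyl-6-methylidene-6H-1,3-dioxin-4-olate (lithium dienolate, not isolated) | C=C1C=C(O[Li])OC(C)(C)O1 | intermediate
4 | 2,2-dimethyl-6-(2-oxopropyl)-4H-1,3-dioxin-4-one | CC(=O)CC1=CC(=O)OC(C)(C)O1 | intermediate
5 | N-methoxy-N-methyloctanamide | CCCCCCCC(=O)N(C)OC | starting material
6 | dilithium dianion of 4, deprotonated at the ring-bound CH2 and the terminal CH3 (not isolated) | C=C(O[Li])C=C1C=C(O[Li])OC(C)(C)O1 | intermediate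
7 | 6-(2,4-dioxoundecyl)-2,2-dimethyl-4H-1,3-dioxin-4-one | CCCCCCCC(=O)CC(=O)CC1=CC(=O)OC(C)(C)O1 | intermediate
8 | 5-heptyl-5-hydroxy-2,2-dimethyl-5,6-dihydro-4H-1,3-benzodioxine-4,7(4aH)-dione (cyclic aldol adduct, racemic diastereomer mixture, not isolated) | CCCCCCCC1(O)CC(=O)C=C2OC(C)(C)OC(=O)C12 | intermediate
9 | 5-heptyl-7-hydroxy-2,2-dimethyl-4H-1,3-benzodioxin-4-one | CCCCCCCc1cc(O)cc2OC(C)(C)OC(=O)c12 | intermediate
10 | 5-heptyl-7-methoxy-2,2-dimethyl-4H-1,3-benzodioxin-4-one | CCCCCCCc1cc(OC)cc2OC(C)(C)OC(=O)c12 | intermediate
11 | 4-methoxy-6-methyl-2H-pyran-2-one | COC1=CC(=O)OC(C)=C1 | starting material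
12 | hexanoyl chloride | CCCCCC(Cl)=O | starting material
13 | lithium 4-methoxy-6-methylidene-6H-pyran-2-olate (lithiated pyranone, not isolated) | COC1=CC(=C)OC(O[Li])=C1 | intermediate
14 | 4-methoxy-6-(2-oxoheptyl)-2H-pyran-2-one | CCCCCC(=O)CC1=CC(OC)=CC(=O)O1 | intermediate
15 | (2E)-3-methoxy-5,7-dioxododec-2-enoic acid (present as its potassium salts, not isolated) | CCCCCC(=O)CC(=O)C/C(OC)=C\C(=O)O | intermediate
16 | 4-hydroxy-2-methoxy-6-pentylbenzoic acid | CCCCCc1cc(O)cc(OC)c1C(=O)O | intermediate
17 | 4-[(2-heptyl-6-hydroxy-4-methoxybenzoyl)oxy]-2-methoxy-6-pentylbenzoic acid (CNP0341430.0) | CCCCCCCc1cc(OC)cc(O)c1C(=O)Oc1cc(CCCCC)c(C(=O)O)c(OC)c1 | target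

**Count and risks**

Total step count: 7. Longest linear sequence: 5 steps (steps 1, 2, 3, 4 and 7); steps 5 and 6 form the second branch.

Steps most likely to fail:

1. Step 7. The phenoxide may add too slowly to the hindered, electron-rich carbonyl of 10 (peri heptyl, para methoxy), the carboxylate may be acylated instead (mixed anhydride, then oligomers), or traces of hydroxide may hydrolyse 10. The fallback would set out from 16 and 10 and come back at 17.
   - 16 would be alkylated at the carboxylate (allyl bromide, KHCO3, DMF) to allyl 4-hydroxy-2-methoxy-6-pentylbenzoate F1.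
   - 10 would be hydrolysed (KOH, aqueous THF, then acid) to 2-heptyl-6-hydroxy-4-methoxybenzoic acid F2.
   - F2 and F1 would be condensed with trifluoroacetic anhydride in toluene (mixed-anhydride depside esterification of the only unchelated phenol) to allyl 4-[(2-heptyl-6-hydroxy-4-methoxybenzoyl)oxy]-2-methoxy-6-pentylbenzoate F3.
   - Pd(PPh3)4 (zerovalent palladium) with PhSiH3 in CH2Cl2 would remove the allyl group and give 17.

2. Step 6. At the carboxylate level the chain may be too poor a carbon nucleophile for the aldol closure, so that hydroxide cleaves the 1,3-diketone (retro-Claisen), the chain recloses to the pyranone on acidification, or the electron-rich acid loses CO2 on warm acidification. The fallback would set out from 14 and come back at 17.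
   - 14 would undergo the same ring transformation at the ester level with sodium benzyl oxide (BnOH, NaH, THF) to give benzyl 4-hydroxy-2-methoxy-6-pentylbenzoate F4.
   - The sodium phenoxide of F4 (NaH, DMF) would open 10 to benzyl 4-[(2-heptyl-6-hydroxy-4-methoxybenzoyl)oxy]-2-methoxy-6-pentylbenzoate F5.
   - Hydrogenolysis (H2, Pd/C, EtOAc) would give 17.

3. Step 2. O-acylation or proton transfer may replace C-acylation of the dianion, and the labile diketo-dioxinone may condense with itself or aromatise without control during work-up. The fallback would set out from 5 and come back at 9.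
   - The dilithium dianion of bought 4-hydroxy-6-methyl-2H-pyran-2-one F6 (LiN(iPr)2, THF, −78 °C) would be acylated at the methyl carbon by 5 to give 4-hydroxy-6-(2-oxononyl)-2H-pyran-2-one F7.
   - Aqueous KOH would turn F7 into 2-heptyl-4,6-dihydroxybenzoic acid F8 (pyranone-to-resorcylate transformation).
   - Acetone with (CF3CO)2O in CF3CO2H would close the acetonide between the carboxyl group and the ortho hydroxyl to give 9.

Further compounds
F1 | step 7 | allyl 4-hydroxy-2-methoxy-6-pentylbenzoate | CCCCCc1cc(O)cc(OC)c1C(=O)OCC=C
F2 | step 7 | 2-heptyl-6-hydroxy-4-methoxybenzoic acid | CCCCCCCc1cc(OC)cc(O)c1C(=O)O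
F3 | step 7 | allyl 4-[(2-heptyl-6-hydroxy-4-methoxybenzoyl)oxy]-2-methoxy-6-pentylbenzoate | CCCCCCCc1cc(OC)cc(O)c1C(=O)Oc1cc(CCCCC)c(C(=O)OCC=C)c(OC)c1
F4 | step 6 | benzyl 4-hydroxy-2-methoxy-6-pentylbenzoate | CCCCCc1cc(O)cc(OC)c1C(=O)OCc1ccccc1
F5 | step 6 | benzyl 4-[(2-heptyl-6-hydroxy-4-methoxybenzoyl)oxy]-2-methoxy-6-pentylbenzoate | CCCCCCCc1cc(OC)cc(O)c1C(=O)Oc1cc(CCCCC)c(C(=O)OCc2ccccc2)c(OC)c1
F6 | step 2 | 4-hydroxy-6-methyl-2H-pyran-2-one | CC1=CC(O)=CC(=O)O1
F7 | step 2 | 4-hydroxy-6-(2-oxononyl)-2H-pyran-2-one | CCCCCCCC(=O)CC1=CC(O)=CC(=O)O1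
F8 | step 2 | 2-heptyl-4,6-dihydroxybenzoic acid | CCCCCCCc1cc(O)cc(O)c1C(=O)O
A1 | direct plan | 2-methoxy-6-methylbenzoic acid | Cc1cccc(OC)c1C(=O)O
A2 | direct plan | tert-butyl 4-hydroxy-2-methoxy-6-pentylbenzoate | CCCCCc1cc(O)cc(OC)c1C(=O)OC(C)(C)C
A3 | direct plan | dec-2-ynoic acid | CCCCCCCC#CC(=O)O
A4 | direct plan | tert-butyl 4-(dec-2-ynoyloxy)-2-methoxy-6-pentylbenzoate | CCCCCCCC#CC(=O)Oc1cc(CCCCC)c(C(=O)OC(C)(C)C)c(OC)c1
A5 | direct plan | 1,3-dimethoxy-1-(trimethylsilyloxy)buta-1,3-diene | C=C(OC)C=C(OC)O[Si](C)(C)C
A6 | direct plan | tert-butyl 4-[(2-heptyl-6-hydroxy-4-methoxybenzoyl)oxy]-2-methoxy-6-pentylbenzoate | CCCCCCCc1cc(OC)cc(O)c1C(=O)Oc1cc(CCCCC)c(C(=O)OC(C)(C)C)c(OC)c1
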